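The constants used here are those of an exercise, and the outcome is calculated.

0.112 mM of acid is what I reckoned on for the end of the feed, against the 0.0200 mM I started with. I left you this flask with the substrate still running in.

substrate 0.0020 M (fed, over 1.2 s); acid 0.0200 mM; time 1.2 s

* part of the substrate that has reacted at 1.2 s
* pH of the solution at 1.2 s

I wrote the balance of acid, the reagent charged in the smaller amount: the catalysed step gives back what it takes, so c(acid) equals its charge plus c(conjugate base). The charge late in the feed counted for less than what the weak acid gives, so I took c(acid) as the root of 6.3 × 10⁻⁶ M times the whole 0.0020 M. Substrate then has a pseudo-first-order loss constant of 4.98 s⁻¹, against 1.11 s⁻¹ at the start. Taking the steadily fed substrate to stand where feed equals loss, I expected 16.7% of the charge to remain at the end; I call this, one over dosing time times loss constant, the feed-to-loss share. That meant 83.3% reacted. I set the side step aside, its half-life on target of 12 s, reckoned as if the whole charge were there at once, being longer than the feed of 1.2 s. Don't change the substrate charge: by the same root, 8.0 × 10⁻⁴ M of it gives 0.0710 mM of acid, less than 0.112 mM.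

The forecast, on the same balance of acid ("The free proton follows from the charge balance"), gave 80% reacted, less than mine, and pH 3.97.

The flask gave 79.7% and pH 3.97.

    substrate + acid → weak acid + acid + target (k1 = 42000 M⁻¹ s⁻¹)
    weak acid ⇌ conjugate base + acid, settled at all times (K2 = 6.3 × 10⁻⁶ M)
    substrate → weak acid + target (k3 = 0.27 s⁻¹)
    substrate + target → side product (k4 = 30 M⁻¹ s⁻¹)

At 1.20 s substrate was going by the acid step 17 times as fast as by the step without acid. The flask held 20.3% of its substrate charge, above the share of 16.7%. For the neighbour flask with 8.0 × 10⁻⁴ M of substrate the share is 25.6%, and that flask held 31%.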